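The target is a 6,8-dihydroxyisochroman-1-one (aromatic ring A fused to lactone ring B) whose C3 carries an undecyl chain C1′–C11′ with OMe at C10′. The route exploits the fact that the C10′ oxygen can stand in temporarily for the ring-B oxygen on the C1 carboxyl, so the nine methylenes C1′–C9′ between the two stereocentres are closed as a ring. Ring-closing metathesis of an (S)-non-8-en-2-yl 2,4-bis(benzyloxy)benzoate carrying an ortho (R)-2-(triethylsilyloxy)hex-5-enyl arm forges C3′=C4′ and a sacrificial 16-membered lactone in one operation. Desilylation lets the C3 oxygen recapture C1, contracting to ring B and freeing C10′–OH for methylation; one hydrogenation finishes.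

Key step: step 7

Remark: the ester is made by Mitsunobu inversion, so the (R)-alcohol from (R)-propylene oxide is used to arrive at the (S)-configured ester; the alkene from step 7 is carried on as its E/Z mixture and drawn E.

Step 1
Reactants: 1 1-bromo-3,5-bis(benzyloxy)benzene; 2 (R)-1,2-epoxyhex-5-ene
Product: 4 (R)-1-[3,5-bis(benzyloxy)phenyl]hex-5-en-2-ol, via arylmagnesium bromide 3 (not isolated)
Conditions: Mg, I2 (cat.), THF, reflux; then CuI (10 mol %), 2, THF, −30 → 0 °C; H2O quench
Reagents that add atoms: none
Why: Copper-catalysed Grignard opening of a terminal epoxide is an SN2 attack at the unsubstituted CH2, so the C–O bond at the stereocentre is untouched and the (R) configuration of 2 becomes C3 of the target.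

Step 2
Reactants: 4 (R)-1-[3,5-bis(benzyloxy)phenyl]hex-5-en-2-ol
Product: 5 (R)-{[1-(3,5-bis(benzyloxy)phenyl)hex-5-en-2-yl]oxy}triethylsilane
Conditions: TESCl, imidazole, CH2Cl2, 0 °C → rt
Reagents that add atoms: chlorotriethylsilane, CC[Si](Cl)(CC)CC
Why: Imidazole-promoted silylation of the secondary alcohol masks the C3 oxygen so that the carboxyl introduced later cannot lactonise early, and triethylsilyl is removed by fluoride under the conditions that trigger the ring contraction.

Step 3
Reactants: 5 (R)-{[1-(3,5-bis(benzyloxy)phenyl)hex-5-en-2-yl]oxy}triethylsilane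
Product: 6 (R)-{[1-(3,5-bis(benzyloxy)-2-bromophenyl)hex-5-en-2-yl]oxy}triethylsilane
Conditions: NBS (1.0 equiv), MeCN, −20 → 0 °C, dark
Reagents that add atoms: N-bromosuccinimide, O=C1CCC(=O)N1Br
Why: Electrophilic aromatic bromination of a 3,5-dialkoxyalkylbenzene with NBS in a polar solvent should go ortho to the alkyl arm and para to a benzyloxy group (the site between the two ethers is shielded), and the doubly activated arene should react much faster than the monosubstituted alkene.

Step 4
Reactants: 6 (R)-{[1-(3,5-bis(benzyloxy)-2-bromophenyl)hex-5-en-2-yl]oxy}triethylsilane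
Product: 8 2,4-bis(benzyloxy)-6-[(R)-2-(triethylsilyloxy)hex-5-enyl]benzoic acid, via aryllithium 7 (not isolated)
Conditions: n-BuLi (1.05 equiv), THF, −78 °C; CO2 (dry gas), −78 → 0 °C; cold dilute HCl to pH 4–5
Reagents that add atoms: carbon dioxide, O=C=O
Why: Bromine–lithium exchange at −78 °C outpaces benzylic or ring deprotonation, carboxylation of the aryllithium places C1 exactly at the brominated carbon, and the cold, only mildly acidic work-up should keep the silyl ether and so prevent lactonisation.

Step 5
Reactants: 9 6-bromohex-1-ene; 10 (R)-propylene oxide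
Product: 12 (R)-non-8-en-2-ol, via hex-5-enylmagnesium bromide 11 (not isolated)
Conditions: Mg, THF, rt → 40 °C; then CuI (10 mol %), 10, THF, −30 → 0 °C; H2O quench
Reagents that add atoms: none
Why: Copper-catalysed Grignard opening at the CH2 terminus of the epoxide leaves the carbinol C–O bond intact, so the (R) configuration of 10 is retained.

Step 6
Reactants: 8 2,4-bis(benzyloxy)-6-[(R)-2-(triethylsilyloxy)hex-5-enyl]benzoic acid; 12 (R)-non-8-en-2-ol
Product: 13 (S)-non-8-en-2-yl 2,4-bis(benzyloxy)-6-[(R)-2-(triethylsilyloxy)hex-5-enyl]benzoate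
Conditions: PPh3, DIAD, THF, 0 °C → rt
Reagents that add atoms: none
Why: In the Mitsunobu esterification the carboxylate displaces the alkoxyphosphonium group by SN2 at the carbinol carbon, which avoids the steric shielding of the 2,6-disubstituted carboxyl and inverts (R)-12 to the (S)-configured C10′–O ester.

Step 7
Reactants: 13 (S)-non-8-en-2-yl 2,4-bis(benzyloxy)-6-[(R)-2-(triethylsilyloxy)hex-5-enyl]benzoate
Product: 14 benzo-fused 16-membered macrolactone (E/Z at C3′=C4′) with (R)-C3–OSiEt3, (S)-C10′ as the methyl-bearing ester carbon and 2,4-bis(benzyloxy) substitution on the arene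
Conditions: second-generation Grubbs catalyst RuCl2(=CHPh)(PCy3)(H2IMes) (5–10 mol %), CH2Cl2 (about 1 mM, slow addition of 13), reflux, Ar sparge; then ethyl vinyl ether
Reagents that add atoms: none
Why: The ruthenium benzylidene exchanges onto one terminal vinyl group, the resulting alkylidene adds [2+2] to the second vinyl group, and cycloreversion of the ruthenacyclobutane releases ethylene and forms C3′=C4′. The closest known reaction type is ring-closing metathesis macrocyclisation of ester-tethered dienes to benzo-fused resorcylate macrolactones with this catalyst. The one ring formed is the 16-membered lactone, closed end to end between the two monosubstituted alkene termini with the new double bond inside the ring. No stereocentre is created; the existing centres lie three and six bonds from the reacting carbons and are untouched, and the E/Z ratio does not matter because the alkene is saturated in step 10. The selectivity needed is ring closure over acyclic diene metathesis oligomerisation: the ester tether makes the reaction intramolecular, high dilution with slow addition and ethylene removal favours the ring, and reversibility lets oligomers back-bite to the macrocycle. Both alkenes are unhindered, and the silyl ether, benzyl ethers and hindered ester should be inert to the catalyst.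

Step 8
Reactants: 14 benzo-fused 16-membered macrolactone
Product: 16 (R)-6,8-bis(benzyloxy)-3-[(S)-10-hydroxyundec-3-en-1-yl]isochroman-1-one (E/Z), via hydroxy macrolactone 15 (not isolated)
Conditions: TBAF (1.5 equiv), THF, 0 °C → rt; H2O work-up
Reagents that add atoms: none
Why: Fluoride desilylation unmasks the C3 alkoxide, which adds to the neighbouring ester carbonyl through a six-membered tetrahedral intermediate (intramolecular transesterification, translactonisation) and expels the C10′ alkoxide, the conjugated strain-free benzo-δ-lactone being the thermodynamic sink and no C–O bond at a stereocentre being broken.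

Step 9
Reactants: 16 (R)-6,8-bis(benzyloxy)-3-[(S)-10-hydroxyundec-3-en-1-yl]isochroman-1-one
Product: 17 (R)-6,8-bis(benzyloxy)-3-[(S)-10-methoxyundec-3-en-1-yl]isochroman-1-one (E/Z)
Conditions: Me3OBF4 (3 equiv), 1,8-bis(dimethylamino)naphthalene (3.5 equiv), 4 Å MS, CH2Cl2, 0 °C → rt
Reagents that add atoms: trimethyloxonium tetrafluoroborate, C[O+](C)C.F[B-](F)(F)F
Why: O-Methylation with Meerwein's salt buffered by a non-nucleophilic amine alkylates the secondary alcohol with retention (only the O–H bond is exchanged) under non-basic conditions that spare the lactone and its benzylic C4–H.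

Step 10
Reactants: 17 (R)-6,8-bis(benzyloxy)-3-[(S)-10-methoxyundec-3-en-1-yl]isochroman-1-one
Product: 19 (R)-6,8-dihydroxy-3-[(S)-10-methoxyundecyl]isochroman-1-one (CNP0242607.1), via saturated dibenzyl ether 18 (not isolated)
Conditions: H2 (1 atm), 10% Pd/C, EtOAc, rt
Reagents that add atoms: none
Why: Heterogeneous catalytic hydrogenation over Pd/C saturates the disubstituted alkene and hydrogenolyses both aryl benzyl ethers in one operation, while the lactone C3–O bond is neither benzylic nor allylic and the stereocentres are not touched.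

Compound list
1 | 1-bromo-3,5-bis(benzyloxy)benzene | Brc1cc(OCc2ccccc2)cc(OCc2ccccc2)c1 | starting material
2 | (R)-1,2-epoxyhex-5-ene | C=CCC[C@@H]1CO1 | starting material
3 | 3,5-bis(benzyloxy)phenylmagnesium bromide | Br[Mg]c1cc(OCc2ccccc2)cc(OCc2ccccc2)c1 | intermediate (not isolated)
4 | (R)-1-[3,5-bis(benzyloxy)phenyl]hex-5-en-2-ol | C=CCC[C@@H](O)Cc1cc(OCc2ccccc2)cc(OCc2ccccc2)c1 | intermediate
5 | (R)-{[1-(3,5-bis(benzyloxy)phenyl)hex-5-en-2-yl]oxy}triethylsilane | C=CCC[C@@H](O[Si](CC)(CC)CC)Cc1cc(OCc2ccccc2)cc(OCc2ccccc2)c1 | intermediate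
6 | (R)-{[1-(3,5-bis(benzyloxy)-2-bromophenyl)hex-5-en-2-yl]oxy}triethylsilane | C=CCC[C@@H](O[Si](CC)(CC)CC)Cc1cc(OCc2ccccc2)cc(OCc2ccccc2)c1Br | intermediate
7 | {2,4-bis(benzyloxy)-6-[(R)-2-(triethylsilyloxy)hex-5-enyl]phenyl}lithium | [Li]c1c(OCc2ccccc2)cc(OCc2ccccc2)cc1C[C@H](O[Si](CC)(CC)CC)CCC=C | intermediate (not isolated)
8 | 2,4-bis(benzyloxy)-6-[(R)-2-(triethylsilyloxy)hex-5-enyl]benzoic acid | OC(=O)c1c(OCc2ccccc2)cc(OCc2ccccc2)cc1C[C@H](O[Si](CC)(CC)CC)CCC=C | intermediate
9 | 6-bromohex-1-ene | C=CCCCCBr | starting material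
10 | (R)-propylene oxide | C[C@@H]1CO1 | starting material
11 | hex-5-enylmagnesium bromide | C=CCCCC[Mg]Br | intermediate (not isolated)
12 | (R)-non-8-en-2-ol | C=CCCCCC[C@@H](C)O | intermediate
13 | (S)-non-8-en-2-yl 2,4-bis(benzyloxy)-6-[(R)-2-(triethylsilyloxy)hex-5-enyl]benzoate | C=CCCCCC[C@H](C)OC(=O)c1c(OCc2ccccc2)cc(OCc2ccccc2)cc1C[C@H](O[Si](CC)(CC)CC)CCC=C | intermediate
14 | benzo-fused 16-membered macrolactone, (R)-C3–OSiEt3, (S)-C10′, C3′=C4′ (E drawn, Z also expected) | C[C@H]1CCCCC/C=C/CC[C@@H](O[Si](CC)(CC)CC)Cc2cc(OCc3ccccc3)cc(OCc3ccccc3)c2C(=O)O1 | intermediate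
15 | desilylated 16-membered hydroxy macrolactone (reacts as its C3 alkoxide) | C[C@H]1CCCCC/C=C/CC[C@@H](O)Cc2cc(OCc3ccccc3)cc(OCc3ccccc3)c2C(=O)O1 | intermediate (not isolated)
16 | (R)-6,8-bis(benzyloxy)-3-[(S)-10-hydroxyundec-3-en-1-yl]isochroman-1-one | C[C@H](O)CCCCC/C=C/CC[C@@H]1Cc2cc(OCc3ccccc3)cc(OCc3ccccc3)c2C(=O)O1 | intermediate
17 | (R)-6,8-bis(benzyloxy)-3-[(S)-10-methoxyundec-3-en-1-yl]isochroman-1-one | CO[C@@H](C)CCCCC/C=C/CC[C@@H]1Cc2cc(OCc3ccccc3)cc(OCc3ccccc3)c2C(=O)O1 | intermediate
18 | (R)-6,8-bis(benzyloxy)-3-[(S)-10-methoxyundecyl]isochroman-1-one | CO[C@@H](C)CCCCCCCCC[C@@H]1Cc2cc(OCc3ccccc3)cc(OCc3ccccc3)c2C(=O)O1 | intermediate (not isolated)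
19 | (R)-6,8-dihydroxy-3-[(S)-10-methoxyundecyl]isochroman-1-one | CO[C@@H](C)CCCCCCCCC[C@@H]1Cc2cc(O)cc(O)c2C(=O)O1 | target

Total step count: 10. Longest linear sequence: 9 (steps 1–4 and 6–10).

Steps most likely to fail

Step 7. Intermolecular metathesis (oligomers, cyclic dimer) may outrun closure of the 16-membered ring, or ruthenium hydride species may shift a double bond before closure and give a ring-contracted homologue. The fallback gives up the tether and forms C3′=C4′ by untethered cross-metathesis. It sets out from acid 8: brief treatment with aqueous HCl in THF removes the silyl group and the hydroxy acid lactonises to (R)-6,8-bis(benzyloxy)-3-(but-3-enyl)isochroman-1-one F1. In parallel, Grignard reagent 11 opens commercial (S)-propylene oxide (C[C@H]1CO1, CuI cat., THF) to (S)-non-8-en-2-ol F2, which is methylated (NaH, MeI, THF) to (S)-8-methoxynon-1-ene F3. Cross-metathesis of F1 with an excess of F3 (3–4 equiv) using the second-generation Grubbs catalyst RuCl2(=CHPh)(PCy3)(H2IMes) in CH2Cl2 at 40 °C should give 17 as an E/Z mixture. The fallback comes back to the route at 17 and makes steps 8 and 9 unnecessary; the homodimer of F3 can be returned to the cross-metathesis.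

Step 3. Bromination may occur between the two benzyloxy groups or at the alkene, or traces of HBr may strip the silyl group and open the way to bromoetherification. The fallback introduces C1 by electrophilic formylation and oxidation instead of halogenation and lithiation. It sets out from 5: Vilsmeier–Haack formylation (POCl3, DMF, 0 °C → rt, aq NaOAc work-up) should give 2,4-bis(benzyloxy)-6-[(R)-2-(triethylsilyloxy)hex-5-enyl]benzaldehyde F4. Pinnick oxidation (NaClO2, NaH2PO4, 2-methylbut-2-ene, t-BuOH/H2O) then leads to acid 8, where the fallback rejoins the route, bypassing steps 3 and 4.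

Step 6. Elimination of the activated secondary alcohol, or incomplete inversion that erodes the configuration at C10′, may compete with the slow attack of the bulky carboxylate. The fallback separates activation from displacement. It sets out from 12, which is converted (MsCl, Et3N, CH2Cl2, 0 °C) into (R)-non-8-en-2-yl methanesulfonate F5. Acid 8 is turned with Cs2CO3 in DMF into cesium 2,4-bis(benzyloxy)-6-[(R)-2-(triethylsilyloxy)hex-5-enyl]benzoate F6, which displaces the mesylate of F5 at 50 °C by SN2 with inversion. The fallback comes back to the route at 13.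

Further compounds
F1 | step 7 | (R)-6,8-bis(benzyloxy)-3-(but-3-enyl)isochroman-1-one | C=CCC[C@@H]1Cc2cc(OCc3ccccc3)cc(OCc3ccccc3)c2C(=O)O1
F2 | step 7 | (S)-non-8-en-2-ol | C=CCCCCC[C@H](C)O
F3 | step 7 | (S)-8-methoxynon-1-ene | C=CCCCCC[C@H](C)OC
F4 | step 3 | 2,4-bis(benzyloxy)-6-[(R)-2-(triethylsilyloxy)hex-5-enyl]benzaldehyde | O=Cc1c(OCc2ccccc2)cc(OCc2ccccc2)cc1C[C@H](O[Si](CC)(CC)CC)CCC=C
F5 | step 6 | (R)-non-8-en-2-yl methanesulfonate | C=CCCCCC[C@@H](C)OS(C)(=O)=O
F6 | step 6 | cesium 2,4-bis(benzyloxy)-6-[(R)-2-(triethylsilyloxy)hex-5-enyl]benzoate | [Cs+].[O-]C(=O)c1c(OCc2ccccc2)cc(OCc2ccccc2)cc1C[C@H](O[Si](CC)(CC)CC)CCC=C
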